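Read each flask as a single number before you spend more substrate on it.

| setting | blue | red | teal | green |
|---|---|---|---|---|
| substrate | 0.800 M | 1.20 M | 0.800 M | 0.800 M |
| partner | 1.60 M | 1.60 M | 0.800 M | 0.530 M |
| catalyst | 0.00800 M | 0.00800 M | 0.00800 M | 0.0160 M |
| time |  |  |  | 140 min |

| blue run: time / min | blue run: [target] / M | red run: time / min | red run: [target] / M | teal run: time / min | teal run: [target] / M |
|---|---|---|---|---|---|
| 5.6 | 0.180 | 5.6 | 0.262 | 5.6 | 0.110 |
| 13 | 0.317 | 13 | 0.453 | 13 | 0.186 |
| 28 | 0.439 | 28 | 0.623 | 28 | 0.300 |
| 63 | 0.573 | 63 | 0.738 | 63 | 0.388 |
| 140 | 0.619 | 140 | 0.826 | 140 | 0.455 |

(each reading ± 0.008 M)

- Overall: substrate + partner -> target, with catalyst as catalyst.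
- Constant volume, constant temperature.
- An order is taken over about fifteen percent of the charge, up and down.

- order of the initial rate in [substrate], near the charge of the blue run, the rate being that where two percent of its substrate are target (one fixed amount of target, the same in the runs compared)
- order of the initial rate in [partner], near the charge of the blue run, the rate being that where two percent of its substrate are target
- target in the green run at 140 min, as a share of the substrate charged

Two chemists look at the runs so far and disagree about green. They share one early reading: at 5.6 min the red flask has turned 21.8% of its substrate and the blue flask 22.5%. The share barely moves with the substrate charge, so the order in substrate reads near one.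

The first chemist holds a balance view: each flask comes to a fixed ratio of target to what is left, whatever the catalyst. In shares of the substrate charge, that ratio reads 3.06 in teal and 2.79 in blue at 140 min. In green the partner is the limiting reagent, at 0.662 of the substrate, and teal's ratio gives 42.3% there. This view keeps its ground as a summary of the last readings of blue and teal, at their catalyst charge of 0.00800 M.

The second chemist holds a clock view, that the turning fades with time and not with nearness to a balance, and this reckoning is mine. Teal has equal charges, and at 140 min its share turned over its share left is 1.32. Call this the dose: the turning received by a flask whose rate goes with catalyst, substrate and partner, with the same sum in its integrated form where charges differ. At 13 min teal's dose is 0.303 and blue's 0.284, so the order in partner also reads near one. Late on they part, for blue's dose at 140 min is 0.997. Teal still gained 8.38% of its substrate after 63 min, which a ratio at rest would not show.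

I take teal's dose, as teal is nearer green in partner, and double it with the catalyst to 2.64. Unwound through green's charges, that gives 53.6%.

The forecast sides with the clock, giving 0.97 (0.82 to 1.08) in substrate, 0.65 (0.48 to 0.85) in partner, where I read near one, and 54% (44% to 60%) for green, saying “That looks like catalyst dying rather than equilibrium”.

The green flask gives 55.3% at 140 min, more than the balance's 42.3%, with orders of 1.0 in substrate and 1.0 in partner.

    catalyst + substrate + partner → target + catalyst (4.392 /M²/min)
    2 substrate → homo dimer (0.008520 /M/min)
    2 partner → lost reagent (0.008940 /M/min)

Where the same amount had been made, blue ran at 0.043 M/min and teal at 0.021 M/min, twice the rate on twice the partner. Green's dose, reckoned from its result through its own charges, is 2.94, which is 2.23 times teal's dose at the same time.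

The earlier runs and the new flask are simulated with constants of no real substance; noise was put on by code.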